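**Plan**
- Retrosynthetic cuts: (i) flavone O1–C8a, which opens the pyranone ring C of the flavone; (ii) flavone C2–C3, the C–C bond of the resulting 1,3-diketone; (iii) the bond from flavanone C3 to C3' of the flavone ring B.
- Enabling feature: in the flavone, O1 sits on C8a of ring A. C8a is ortho to the C4 carbonyl (through C4a) and meta to the oxygens on C5 and C7, so a fluorine on that carbon can be displaced by the enolate oxygen of the open diketone.
- Forward order: the flavanone rings come intact from (S)-naringenin. Its C3 is arylated with a 3-bromo-4-benzyloxybenzoate (future ring B), the ester is extended by Claisen condensation with a 2-fluoroacetophenone (future ring A), and the flavone ring C closes last.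
- Stereochemistry: C2 (S) is taken from naringenin. C3 (R) is set trans to the C2 aryl group in the arylation. Both are kept away from base by holding C4 as a silylated carbinol from step 9 to step 12.

Key step: step 11

Assumption: the configuration at C4 of the carbinol-level compounds 12, 13 and 15–17 is left open (either epimer or both are carried), because C4 returns to a ketone in step 13.

Step 1
Reactants: 1 1-fluoro-3,5-dimethoxybenzene
Product: 3 1-(2-fluoro-6-hydroxy-4-methoxyphenyl)ethanone, via dimethoxy ketone 2 (not isolated)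
Conditions: AcCl (1.1 equiv), AlCl3 (2.5 equiv), CH2Cl2, 0 °C → 40 °C; ice/1 M HCl
Reagents that add atoms: acetyl chloride, CC(Cl)=O
Why: Friedel–Crafts acylation should occur at C2 of 1 (para to one methoxy group, ortho to the other, and less crowded than the site between the two methoxy groups), after which excess AlCl3 cleaves only the methoxy group ortho to the new carbonyl through its six-membered aluminium chelate (chelation-directed demethylation).

Step 2
Reactants: 3 1-(2-fluoro-6-hydroxy-4-methoxyphenyl)ethanone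
Product: 4 1-[2-(benzyloxy)-6-fluoro-4-methoxyphenyl]ethanone
Conditions: BnBr, K2CO3, DMF, 60 °C
Reagents that add atoms: benzyl bromide, BrCc1ccccc1
Why: Williamson ether synthesis on the chelated phenol, which needs gentle heating but has no competing nucleophilic site.

Step 3
Reactants: 5 methyl 3-bromo-4-hydroxybenzoate
Product: 6 methyl 4-(benzyloxy)-3-bromobenzoate
Conditions: BnBr, K2CO3, acetone, reflux
Reagents that add atoms: benzyl bromide, BrCc1ccccc1
Why: Williamson ether synthesis of an acidic phenol para to an ester; the ester and the aryl bromide are inert to carbonate.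

Step 4
Reactants: 7 (S)-naringenin
Product: 8 (S)-4',7-di-O-benzylnaringenin
Conditions: BnOH (2.3 equiv), PPh3 (2.4 equiv), DIAD (2.4 equiv), THF, 0 °C → rt
Reagents that add atoms: benzyl alcohol, OCc1ccccc1
Why: Mitsunobu etherification alkylates the two acidic phenols (7-OH and 4'-OH) under essentially neutral conditions and leaves the chelated 5-OH alone, so no carbonate-type base is present that could open ring C to the chalcone and erode C2.

Step 5
Reactants: 8 (S)-4',7-di-O-benzylnaringenin
Product: 9 (S)-4',5,7-tri-O-benzylnaringenin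
Conditions: NaH (1.0 equiv), DMF, 0 °C; BnBr (1.2 equiv), Bu4NI (cat.), 0 °C → rt
Reagents that add atoms: benzyl bromide, BrCc1ccccc1
Why: Williamson ether synthesis in which one equivalent of NaH turns the 5-OH into its phenoxide, the only base present and too weak to enolise C3, so benzylation should proceed without retro-oxa-Michael ring opening or loss of configuration at C2.

Step 6
Reactants: 9 (S)-4',5,7-tri-O-benzylnaringenin
Product: 10 trimethylsilyl enol ether of 9
Conditions: Me3SiOTf (1.3 equiv), Et3N (2 equiv), CH2Cl2, 0 °C; non-aqueous work-up, used crude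
Reagents that add atoms: trimethylsilyl trifluoromethanesulfonate, C[Si](C)(C)OS(=O)(=O)C(F)(F)F
Why: Soft enolisation (silyl triflate with a tertiary amine) traps the C3–C4 enol as its silyl ether without forming a metal enolate that could expel the ring-A aryloxide, so C2 is untouched.

Step 7
Reactants: 10 trimethylsilyl enol ether of 9; 6 methyl 4-(benzyloxy)-3-bromobenzoate
Product: 11 (2S,3R)-3-aryl flavanone ester (2,3-trans)
Conditions: Pd(OAc)2 (5 mol%), P(t-Bu)3 (10 mol%), Bu3SnF (1.4 equiv), CsF (1.4 equiv), toluene, 85 °C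
Reagents that add atoms: none
Why: Palladium-catalysed ketone α-arylation in its enol silane variant: a tributyltin enolate formed by Si-to-Sn exchange (the tin fluoride being regenerated by CsF) transmetalates to the arylpalladium bromide without a free basic enolate, reductive elimination places the aryl group on the face of C3 opposite the C2 aryl group, and the acidic C3–H lets any cis isomer settle to the diequatorial 2,3-trans (3R) ketone.

Step 8
Reactants: 11 (2S,3R)-3-aryl flavanone ester
Product: 12 flavan-4-ol ester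
Conditions: NaBH4, THF/MeOH (4:1), 0 °C
Reagents that add atoms: none
Why: Borohydride reduction of the aryl ketone at 0 °C leaves the methyl benzoate intact; hydride is expected to arrive anti to the C3 aryl group, but the new C4 centre is not needed because it is reoxidised in step 13.

Step 9
Reactants: 12 flavan-4-ol ester
Product: 13 C4 tert-butyldimethylsilyl ether ester
Conditions: t-BuMe2SiOTf, 2,6-lutidine, CH2Cl2, −78 °C → 0 °C
Reagents that add atoms: tert-butyldimethylsilyl trifluoromethanesulfonate, CC(C)(C)[Si](C)(C)OS(=O)(=O)C(F)(F)F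
Why: O-silylation with a silyl triflate and a hindered pyridine base caps the crowded benzylic carbinol at low temperature before the electron-rich C4 position can ionise, giving a base-stable mask for the flavanone carbonyl.

Step 10
Reactants: 4 1-[2-(benzyloxy)-6-fluoro-4-methoxyphenyl]ethanone; 13 C4 tert-butyldimethylsilyl ether ester
Product: 15 1-(2-fluoroaryl)-3-aryl-1,3-diketone (C4 silyl ether), via lithium enolate 14 (not isolated)
Conditions: 4 (2.2 equiv), LiN(SiMe3)2 (2.3 equiv), THF, −78 °C; then 13, −78 °C → rt; aq NH4Cl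
Reagents that add atoms: none
Why: Crossed Claisen condensation in which the preformed lithium enolate of the methyl ketone attacks the non-enolisable aryl methyl ester and the stabilised diketonate drives the equilibrium, while the silyl-protected flavan has no acidic C–H.

Step 11
Reactants: 15 1-(2-fluoroaryl)-3-aryl-1,3-diketone (C4 silyl ether)
Product: 16 protected biflavonoid with the flavanone C4 as silyl ether
Conditions: K2CO3 (3 equiv), DMF, 90 °C
Reagents that add atoms: none
Why: K2CO3 deprotonates the diketone, and the enolate oxygen on the carbon that carries the future ring B adds to the fluorine-bearing carbon (future C8a); the Meisenheimer intermediate is stabilised by the ortho acyl group (future C4 carbonyl) and collapses with loss of fluoride (addition–elimination SNAr). The closest known reactions are the carbonate-mediated cyclisation of 1-(2-haloaryl)-1,3-diketones to flavones and of 2-fluoro-2'-hydroxybenzophenones to xanthones. The flavone ring C closes as a six-membered ring by attack on an sp2 carbon, formally 6-endo-trig with respect to the C8a=C4a bond that takes up the charge. No stereocentre is formed, and the existing C2 and C3 of the flavanone are safe because C4 is a silylated carbinol, so carbonate can neither enolise C3 nor open the O1–C2 bond. The step needs O- over C-arylation of the ambident enolate: only oxygen can reach the C–F carbon in a six-membered ring (carbon would close a four-membered ring). Both ring-A alkoxy groups are meta to fluorine and do not push electron density onto the attacked carbon.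

Step 12
Reactants: 16 protected biflavonoid with the flavanone C4 as silyl ether
Product: 17 protected biflavonoid with free C4 carbinol
Conditions: Bu4NF, THF, rt → 40 °C
Reagents that add atoms: none
Why: Fluoride-induced desilylation, driven by the Si–F bond, frees the hindered carbinol without touching the benzyl ethers or the flavone.

Step 13
Reactants: 17 protected biflavonoid with free C4 carbinol
Product: 18 penta-O-benzyl ether of the target
Conditions: Dess–Martin periodinane (1.5 equiv), NaHCO3, CH2Cl2, 0 °C → rt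
Reagents that add atoms: none
Why: Dess–Martin oxidation under bicarbonate buffer converts the secondary benzylic alcohol into the flavanone ketone under neutral conditions, so the now acidic C3–H and the O1–C2 bond see no base and the more stable 2,3-trans arrangement is kept.

Step 14
Reactants: 18 penta-O-benzyl ether of the target
Product: 19 target compound CNP0361110.2
Conditions: H2 (1 atm), 10% Pd/C, EtOAc/MeOH, rt
Reagents that add atoms: none
Why: Catalytic hydrogenolysis of the five aryl benzyl ethers is expected to be much faster than reduction of the flavone C2=C3 bond, the flavanone carbonyl or the cyclic C2–O1 benzylic ether, and the neutral medium leaves both stereocentres untouched.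

**Compound list**
1 | 1-fluoro-3,5-dimethoxybenzene | COc1cc(F)cc(OC)c1 | starting material
2 | 1-(2-fluoro-4,6-dimethoxyphenyl)ethanone | CC(=O)c1c(F)cc(OC)cc1OC | intermediate (not isolated)
3 | 1-(2-fluoro-6-hydroxy-4-methoxyphenyl)ethanone | CC(=O)c1c(F)cc(OC)cc1O | intermediate
4 | 1-[2-(benzyloxy)-6-fluoro-4-methoxyphenyl]ethanone | CC(=O)c1c(F)cc(OC)cc1OCc1ccccc1 | intermediate
5 | methyl 3-bromo-4-hydroxybenzoate | COC(=O)c1ccc(O)c(Br)c1 | starting material
6 | methyl 4-(benzyloxy)-3-bromobenzoate | COC(=O)c1ccc(OCc2ccccc2)c(Br)c1 | intermediate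
7 | (S)-naringenin, (2S)-5,7-dihydroxy-2-(4-hydroxyphenyl)chroman-4-one | O=C1C[C@@H](c2ccc(O)cc2)Oc2cc(O)cc(O)c21 | starting material
8 | (2S)-7-(benzyloxy)-2-[4-(benzyloxy)phenyl]-5-hydroxychroman-4-one | O=C1C[C@@H](c2ccc(OCc3ccccc3)cc2)Oc2cc(OCc3ccccc3)cc(O)c21 | intermediate
9 | (2S)-5,7-bis(benzyloxy)-2-[4-(benzyloxy)phenyl]chroman-4-one | O=C1C[C@@H](c2ccc(OCc3ccccc3)cc2)Oc2cc(OCc3ccccc3)cc(OCc3ccccc3)c21 | intermediate
10 | (2S)-5,7-bis(benzyloxy)-2-[4-(benzyloxy)phenyl]-4-(trimethylsilyloxy)-2H-chromene | C[Si](C)(C)OC1=C[C@@H](c2ccc(OCc3ccccc3)cc2)Oc2cc(OCc3ccccc3)cc(OCc3ccccc3)c21 | intermediate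
11 | methyl 4-(benzyloxy)-3-{(2S,3R)-5,7-bis(benzyloxy)-2-[4-(benzyloxy)phenyl]-4-oxochroman-3-yl}benzoate (2,3-trans) | COC(=O)c1ccc(OCc2ccccc2)c([C@H]3C(=O)c4c(OCc5ccccc5)cc(OCc5ccccc5)cc4O[C@@H]3c3ccc(OCc4ccccc4)cc3)c1 | intermediate
12 | methyl 4-(benzyloxy)-3-{2,3-trans-5,7-bis(benzyloxy)-2-[4-(benzyloxy)phenyl]-4-hydroxychroman-3-yl}benzoate; C2 (S) and C3 arranged in space as in 11, C4 open | COC(=O)c1ccc(OCc2ccccc2)c([C@H]3C(O)c4c(OCc5ccccc5)cc(OCc5ccccc5)cc4O[C@@H]3c3ccc(OCc4ccccc4)cc3)c1 | intermediate
13 | methyl 4-(benzyloxy)-3-{2,3-trans-5,7-bis(benzyloxy)-2-[4-(benzyloxy)phenyl]-4-(tert-butyldimethylsilyloxy)chroman-3-yl}benzoate; C2 and C3 as in 11, C4 open | COC(=O)c1ccc(OCc2ccccc2)c([C@H]3C(O[Si](C)(C)C(C)(C)C)c4c(OCc5ccccc5)cc(OCc5ccccc5)cc4O[C@@H]3c3ccc(OCc4ccccc4)cc3)c1 | intermediate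
14 | lithium 1-[2-(benzyloxy)-6-fluoro-4-methoxyphenyl]ethen-1-olate | [Li+].[O-]C(=C)c1c(F)cc(OC)cc1OCc1ccccc1 | intermediate (not isolated)
15 | 1-[2-(benzyloxy)-6-fluoro-4-methoxyphenyl]-3-{4-(benzyloxy)-3-[2,3-trans-5,7-bis(benzyloxy)-2-(4-(benzyloxy)phenyl)-4-(tert-butyldimethylsilyloxy)chroman-3-yl]phenyl}propane-1,3-dione; C2 and C3 as in 11, C4 open | COc1cc(F)c(C(=O)CC(=O)c2ccc(OCc3ccccc3)c([C@H]3C(O[Si](C)(C)C(C)(C)C)c4c(OCc5ccccc5)cc(OCc5ccccc5)cc4O[C@@H]3c3ccc(OCc4ccccc4)cc3)c2)c(OCc2ccccc2)c1 | intermediate
16 | 5-(benzyloxy)-2-{4-(benzyloxy)-3-[2,3-trans-5,7-bis(benzyloxy)-2-(4-(benzyloxy)phenyl)-4-(tert-butyldimethylsilyloxy)chroman-3-yl]phenyl}-7-methoxy-4H-chromen-4-one; C2 and C3 of the chroman as in 11, C4 open | COc1cc(OCc2ccccc2)c2c(=O)cc(-c3ccc(OCc4ccccc4)c([C@H]4C(O[Si](C)(C)C(C)(C)C)c5c(OCc6ccccc6)cc(OCc6ccccc6)cc5O[C@@H]4c4ccc(OCc5ccccc5)cc4)c3)oc2c1 | intermediate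
17 | 5-(benzyloxy)-2-{4-(benzyloxy)-3-[2,3-trans-5,7-bis(benzyloxy)-2-(4-(benzyloxy)phenyl)-4-hydroxychroman-3-yl]phenyl}-7-methoxy-4H-chromen-4-one; C2 and C3 of the chroman as in 11, C4 open | COc1cc(OCc2ccccc2)c2c(=O)cc(-c3ccc(OCc4ccccc4)c([C@H]4C(O)c5c(OCc6ccccc6)cc(OCc6ccccc6)cc5O[C@@H]4c4ccc(OCc5ccccc5)cc4)c3)oc2c1 | intermediate
18 | 5-(benzyloxy)-2-{4-(benzyloxy)-3-[(2S,3R)-5,7-bis(benzyloxy)-2-(4-(benzyloxy)phenyl)-4-oxochroman-3-yl]phenyl}-7-methoxy-4H-chromen-4-one | COc1cc(OCc2ccccc2)c2c(=O)cc(-c3ccc(OCc4ccccc4)c([C@H]4C(=O)c5c(OCc6ccccc6)cc(OCc6ccccc6)cc5O[C@@H]4c4ccc(OCc5ccccc5)cc4)c3)oc2c1 | intermediate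
19 | 5-hydroxy-2-{4-hydroxy-3-[(2S,3R)-5,7-dihydroxy-2-(4-hydroxyphenyl)-4-oxochroman-3-yl]phenyl}-7-methoxy-4H-chromen-4-one (CNP0361110.2) | COc1cc(O)c2c(=O)cc(-c3ccc(O)c([C@H]4C(=O)c5c(O)cc(O)cc5O[C@@H]4c4ccc(O)cc4)c3)oc2c1 | target

**Step count**
Total: 14 steps. Longest linear sequence: 11 steps (7 → 19, steps 4–14).

**Steps most likely to fail**

Step 7. Transmetalation and reductive elimination may stall at the crowded C3 with an ortho-substituted aryl bromide. At 85 °C the metal enolate may also expel the ring-A aryloxide, which would open ring C and erode C2. The fallback sets out from 10 and returns at 11, and uses a fluoride-free copper-catalysed arylation of the enol silane with a diaryliodonium salt at room temperature. Commercial methyl 4-hydroxy-3-iodobenzoate would be benzylated (BnBr, K2CO3, acetone) to methyl 4-(benzyloxy)-3-iodobenzoate F1. Oxidation with mCPBA and TsOH·H2O in MeCN would give the hydroxy(tosyloxy)iodoarene F2, trapped in the same flask with 1,3,5-trimethoxybenzene as the aryl(2,4,6-trimethoxyphenyl)iodonium tosylate F3. F3 would then transfer its benzoate aryl group to 10 with Cu(OTf)2 (10 mol%) and 2,6-di-tert-butylpyridine in CH2Cl2, giving 11 after the same trans equilibration.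

Step 10. The electron-rich methyl benzoate is a sluggish acceptor, so enolate 14 may be consumed by proton transfer or self-aldol addition before acylation occurs. The fallback sets out from 13 and returns at 15, and replaces the ester by a more reactive acyl donor. Saponification (LiOH, THF/MeOH/H2O, then mild acidification) would give the carboxylic acid F4. 1,1'-Carbonyldiimidazole in THF would convert it into the acyl imidazolide F5. F5 would be added to enolate 14 (2.2 equiv, THF, −78 °C → 0 °C) to give 15.

Step 11. Addition of the enolate oxygen may be too slow, because the acyl group flanked by fluorine and benzyloxy is twisted out of the plane of the electron-rich ring A. On prolonged heating, retro-Claisen cleavage of the diketone by traces of water and carbonate would compete. The fallback sets out from 13 and returns at 16; it keeps the O1–C8a disconnection but uses a second, small and inductively activating fluorine. Commercially available 1-(2,6-difluoro-4-methoxyphenyl)ethanone would be deprotonated with LiN(SiMe3)2 to its lithium enolate F6. Condensation with 13 as in step 10 would give the difluoro diketone F7. K2CO3 in DMF should then close it to the 5-fluoroflavone F8. The remaining C5 fluorine, ortho to the C4 carbonyl, would be displaced by BnONa (BnOH, NaH, THF/DMF, 0 °C → rt) to give 16.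

**Further compounds**
F1 | step 7 | methyl 4-(benzyloxy)-3-iodobenzoate | COC(=O)c1ccc(OCc2ccccc2)c(I)c1
F2 | step 7 | methyl 4-(benzyloxy)-3-[hydroxy(tosyloxy)iodo]benzoate | COC(=O)c1ccc(OCc2ccccc2)c([I](O)OS(=O)(=O)c2ccc(C)cc2)c1
F3 | step 7 | [2-(benzyloxy)-5-(methoxycarbonyl)phenyl](2,4,6-trimethoxyphenyl)iodonium 4-methylbenzenesulfonate | COC(=O)c1ccc(OCc2ccccc2)c([I+]c2c(OC)cc(OC)cc2OC)c1.Cc1ccc(S(=O)(=O)[O-])cc1
F4 | step 10 | 4-(benzyloxy)-3-{2,3-trans-5,7-bis(benzyloxy)-2-[4-(benzyloxy)phenyl]-4-(tert-butyldimethylsilyloxy)chroman-3-yl}benzoic acid | OC(=O)c1ccc(OCc2ccccc2)c([C@H]3C(O[Si](C)(C)C(C)(C)C)c4c(OCc5ccccc5)cc(OCc5ccccc5)cc4O[C@@H]3c3ccc(OCc4ccccc4)cc3)c1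
F5 | step 10 | N-acyl imidazole (imidazolide) of F4 | O=C(n1ccnc1)c1ccc(OCc2ccccc2)c([C@H]3C(O[Si](C)(C)C(C)(C)C)c4c(OCc5ccccc5)cc(OCc5ccccc5)cc4O[C@@H]3c3ccc(OCc4ccccc4)cc3)c1
F6 | step 11 | lithium 1-(2,6-difluoro-4-methoxyphenyl)ethen-1-olate | [Li+].[O-]C(=C)c1c(F)cc(OC)cc1F
F7 | step 11 | 1-(2,6-difluoro-4-methoxyphenyl)-3-{4-(benzyloxy)-3-[2,3-trans-5,7-bis(benzyloxy)-2-(4-(benzyloxy)phenyl)-4-(tert-butyldimethylsilyloxy)chroman-3-yl]phenyl}propane-1,3-dione | COc1cc(F)c(C(=O)CC(=O)c2ccc(OCc3ccccc3)c([C@H]3C(O[Si](C)(C)C(C)(C)C)c4c(OCc5ccccc5)cc(OCc5ccccc5)cc4O[C@@H]3c3ccc(OCc4ccccc4)cc3)c2)c(F)c1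
F8 | step 11 | 2-{4-(benzyloxy)-3-[2,3-trans-5,7-bis(benzyloxy)-2-(4-(benzyloxy)phenyl)-4-(tert-butyldimethylsilyloxy)chroman-3-yl]phenyl}-5-fluoro-7-methoxy-4H-chromen-4-one | COc1cc(F)c2c(=O)cc(-c3ccc(OCc4ccccc4)c([C@H]4C(O[Si](C)(C)C(C)(C)C)c5c(OCc6ccccc6)cc(OCc6ccccc6)cc5O[C@@H]4c4ccc(OCc5ccccc5)cc4)c3)oc2c1
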